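The numbers in the tables were generated by integration for substances that don't exist, noise included.

Amounts first: in the south-east run, which is the very flask asked about, the readings from 8.00 h on average 21.1 %, so 0.317 M of target stands against 0.75 M of coupling partner charged, a ratio of 0.422. In the east run, with twice the coupling partner at 26 °C, the last 3 readings average 37.6 %, so 0.565 M stands against 1.5 M, a ratio of 0.376.

common to all: substrate 1.5 M
- south-east: coupling partner 0.75 M; temperature 20 °C; the very flask that is asked about, followed so far
- east: coupling partner 1.5 M; temperature 26 °C; run made earlier
- flask: coupling partner 0.750 M; temperature 20 °C; time 2.0 d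

| run | time / h | target / % |
|---|---|---|
| south-east | 4.00 | 19.5 |
| south-east | 8.00 | 21.4 |
| south-east | 15.0 | 21.1 |
| south-east | 25.0 | 20.7 |
| south-east | 50.0 | 21.2 |
| east | 0.500 | 23.3 |
| east | 1.00 | 31.5 |
| east | 2.00 | 37.1 |
| east | 4.00 | 37.5 |
| east | 8.00 | 38.3 |

(readings scatter by 0.5 percentage points)

- additions bring no volume worth counting
- the numbers in the tables scatter with a standard deviation of 0.5 percentage points
- a reading or a percentage of target counts all its forms, free or not

- teal: at 2.0 d add coupling partner, 100 % of the amount charged, then wait 25 h
- amber: change nothing and wait 25 h more
- grey: at 2.0 d add substrate, 50.0 % of the amount charged, then wait 25 h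
- violet: at 2.0 d raise the temperature by 25 K, then wait 25 h

- target, in percent of the substrate first charged, at 2.0 d
- which option adds most target ("none" when 2 percentage points or less is all one gets) (teal / amber / grey / violet / none)
- target present, in percent of the substrate first charged, after grey
- target present, in percent of the substrate first charged, after violet

We carry this ratio, target at the plateau over coupling partner charged, as the yield on partner φ. The readings do not exclude an equilibrium, but we commit to another reading: the coupling partner, charged below the 1.5 M of substrate, is the limiting reagent, and φ is the share of it that ends as target. Our own reckoning for the flask is then φ times 0.750 M over 1.5 M, which gives 21.1 % now. Grey and violet bring no coupling partner, so we expect them to stay at that figure. Teal adds 100 % of the amount of coupling partner charged, and scaling φ by the substrate not yet turned into target gives us a gain of 17 percentage points. The forecast, which holds that “the equilibrium reading is likely but unproven”, gives 21.1 %, names teal as best, and differs from us with 26.7 % after grey and 24 % after violet.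

The flask gives 21.0 % at 2.0 d, 21.0 % after grey and 21.0 % after violet, while teal reaches 32.8 %, so teal is best. At 48.0 h the flask holds 0 % of its coupling partner.

    substrate ⇌ other conformer (K = 0.540, k = 0.180 h⁻¹, Ea = 90.0 kJ mol⁻¹, ΔH = −1.00 kJ mol⁻¹)
    substrate + coupling partner → target (k = 0.290 M⁻¹ h⁻¹, Ea = 77.0 kJ mol⁻¹)
    coupling partner + other conformer → isomer of the product (k = 0.740 M⁻¹ h⁻¹, Ea = 80.0 kJ mol⁻¹)
    crystals ⇌ target, rate k4*(cs4 - [target]) while solid is left; crystals form when [target] > cs4 (solubility = 0.0780 M, k = 4.80 h⁻¹)
    coupling partner → decomposed reagent (k = 0.340 h⁻¹, Ea = 82.0 kJ mol⁻¹)
    (constants at 20 °C)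

In the flask, teal's second charge yields 0.237 of target per coupling partner added, less than the 0.422 read off the south-east run for the first charge. For the neighbour charged with 0.19 M, φ gives 5.35 %, and that flask stands at 5.52 %.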